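**Strategy**

The dihydropyran ring is opened at C4–C4a and C3–C2, which leaves its CH2–CH(OH) unit (C4–C3) as a two-carbon linchpin between the phloroglucinol carbon C4a and the gem-dimethyl carbon C2. The feature exploited is the oxygen on C3: it can first be boron. A vinylboron "ate" complex serves as the linchpin. One enantioselective palladium-catalysed conjunctive cross-coupling attaches an aryl bromide to C4 while an isopropenyl group migrates from boron to C3. The precursor is 2-bromo-1,3,5-tris(methoxymethoxy)benzene plus a vinyl(isopropenyl)borate. Boron-to-oxygen exchange, closure of an ortho oxygen onto the isopropenyl group, ring lithiation–acylation and deprotection complete the chalcone.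

Key step: step 3

Remark on numbering: chroman numbering (O1, C2, C3, C4, C4a, C5–C8, C8a) is used for the pyran-fused ring throughout; the target is (3R).

Assumption: the (Sp,Sp) antipode of the ligand is taken to give the (R)-boronate; the sense is checked on alcohol 8 by chiral HPLC and the mirror-image ligand is used if it proves opposite.

**Route**

Step 1
Reactants: 1 phloroglucinol (benzene-1,3,5-triol)
Product: 2 1,3,5-tris(methoxymethoxy)benzene
Conditions: MOMCl (3.6 equiv), i-Pr2NEt, CH2Cl2/DMF, 0 °C → rt
Reagents that add atoms: chloromethyl methyl ether (MOMCl), COCCl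
Why: Williamson-type O-alkylation of all three phenols with a hard alkoxymethyl chloride gives the tris-MOM ether, which later serves both as protection and as directing group.

Step 2
Reactants: 2 1,3,5-tris(methoxymethoxy)benzene
Product: 3 2-bromo-1,3,5-tris(methoxymethoxy)benzene
Conditions: NBS (1.0 equiv), CH2Cl2, −78 → 0 °C, dark
Reagents that add atoms: N-bromosuccinimide (NBS), O=C1CCC(=O)N1Br
Why: Electrophilic aromatic bromination of a strongly activated ring whose three C–H positions are equivalent, so one monobromide results when stoichiometry and temperature are kept low.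

Step 3
Reactants: 3 2-bromo-1,3,5-tris(methoxymethoxy)benzene; 4 vinylboronic acid pinacol ester; 5 isopropenylmagnesium bromide
Product: 8 (2R)-3-methyl-1-[2,4,6-tris(methoxymethoxy)phenyl]but-3-en-2-ol, via borate complex 6 (not isolated), via allylic boronate 7 (not isolated)
Conditions: 4 + 5, THF, 0 °C → rt; then 3, NaOTf (CF3SO3Na), Pd(OAc)2 (2 mol %), (Sp,Sp)-MandyPhos [2,2′-bis(α-(dimethylamino)benzyl)-1,1′-bis(diphenylphosphino)ferrocene] (2.4 mol %), THF/DMSO, 60 °C; then 3 M NaOH, 30% H2O2, 0 °C → rt
Reagents that add atoms: hydrogen peroxide, OO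
Why: Zerovalent palladium with the bisphosphine inserts into the C–Br bond of 3, NaOTf strips the bromide, and the cationic arylpalladium binds the unsubstituted vinyl group of borate 6; this triggers a 1,2-metallate shift in which the isopropenyl group moves from boron to the boron-bearing carbon (the C3–C2 bond) while palladium takes the terminal carbon, and reductive elimination then forms the aryl–CH2 bond (C4a–C4). The closest known reaction type is the enantioselective palladium-catalysed conjunctive cross-coupling of bis(alkenyl)borates, in which the less substituted alkene is the acceptor and the more substituted alkenyl group migrates. No ring is closed here; the pyran ring closes in step 4. The only new stereocentre, C3, is set by the twofold-symmetric chiral ligand, which selects the face of the vinyl group that palladium binds (migration is anti to palladium and stereospecific), and it survives the oxidation because the boron-to-oxygen migration proceeds with retention. The step needs conjunctive coupling to outrun direct Suzuki-type transfer of an alkenyl group, and needs the vinyl rather than the isopropenyl group to be activated; the chelating wide-bite-angle ligand, the non-coordinating triflate counter-ion and the lower substitution of the vinyl group are relied on for both.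

Step 4
Reactants: 8 (2R)-3-methyl-1-[2,4,6-tris(methoxymethoxy)phenyl]but-3-en-2-ol
Product: 10 (3R)-5,7-bis(methoxymethoxy)-2,2-dimethyl-3,4-dihydro-2H-chromen-3-ol, via organomercurial 9 (not isolated)
Conditions: Hg(OCOCF3)2 (2.2 equiv), NaHCO3, CH2Cl2, −20 → 0 °C; then NaBH4, 3 M NaOH, 0 °C
Reagents that add atoms: none
Why: Proposed new method: divalent mercury converts the 1,1-disubstituted alkene into a mercurinium ion whose tertiary carbon is attacked (6-exo) by the oxygen of either of the two equivalent ortho MOM ethers, the resulting oxonium ion sheds its methoxymethyl group to trifluoroacetate, and NaBH4 replaces C–Hg by C–H, so the gem-dimethyl ether forms without a free carbocation next to the C3 carbinol and C3 is untouched; the closest known reaction types are the oxymercuration–demercuration of ortho-alkenylphenols to 2,2-dimethylchromans and cycloetherifications in which a benzyl or aryl methyl ether oxygen attacks a mercury- or iodine-activated π bond with loss of its alkyl group.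

Step 5
Reactants: 11 1-bromo-4-(methoxymethoxy)benzene; 12 N-methoxy-N-methylacrylamide
Product: 13 (2E)-N-methoxy-3-[4-(methoxymethoxy)phenyl]-N-methylprop-2-enamide
Conditions: Pd(OAc)2 (3 mol %), P(o-tol)3, Et3N, DMF, 100 °C
Reagents that add atoms: none
Why: Mizoroki–Heck arylation of the acrylamide, where syn insertion and syn β-hydride elimination give the E-cinnamamide.

Step 6
Reactants: 10 (3R)-5,7-bis(methoxymethoxy)-2,2-dimethyl-3,4-dihydro-2H-chromen-3-ol; 13 (2E)-N-methoxy-3-[4-(methoxymethoxy)phenyl]-N-methylprop-2-enamide
Product: 16 (2E)-1-[(3R)-3-hydroxy-5,7-bis(methoxymethoxy)-2,2-dimethyl-3,4-dihydro-2H-chromen-6-yl]-3-[4-(methoxymethoxy)phenyl]prop-2-en-1-one, via dilithio species 14 (not isolated), via tetrahedral lithium adduct 15 (not isolated)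
Conditions: n-BuLi (2.3 equiv), THF, −20 → 0 °C; then 13, −78 → 0 °C; aq NH4Cl
Reagents that add atoms: none
Why: After the first equivalent forms the C3 alkoxide, directed ortho-metalation should remove the C6 proton between two chelating MOM ethers in preference to C8–H (one MOM neighbour and the hindered ring oxygen), and the aryllithium then adds 1,2 to the enamide in a Weinreb ketone synthesis whose chelated adduct releases the E-enone only on work-up.

Step 7
Reactants: 16 (2E)-1-[(3R)-3-hydroxy-5,7-bis(methoxymethoxy)-2,2-dimethyl-3,4-dihydro-2H-chromen-6-yl]-3-[4-(methoxymethoxy)phenyl]prop-2-en-1-one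
Product: 17 (2E)-3-(4-hydroxyphenyl)-1-[(3R)-3,5,7-trihydroxy-2,2-dimethyl-3,4-dihydro-2H-chromen-6-yl]prop-2-en-1-one (target)
Conditions: 3 M aq HCl, MeOH, rt → 40 °C, short reaction time
Reagents that add atoms: none
Why: Acid-catalysed acetal exchange with methanol should free the three phenols under conditions mild enough to leave the C3 alcohol, the tertiary alkyl aryl ether of the pyran ring and the E-enone unchanged.

**Compound list**

1 | phloroglucinol (benzene-1,3,5-triol) | Oc1cc(O)cc(O)c1 | starting material
2 | 1,3,5-tris(methoxymethoxy)benzene | COCOc1cc(OCOC)cc(OCOC)c1 | intermediate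
3 | 2-bromo-1,3,5-tris(methoxymethoxy)benzene | COCOc1cc(OCOC)c(Br)c(OCOC)c1 | intermediate
4 | vinylboronic acid pinacol ester (4,4,5,5-tetramethyl-2-vinyl-1,3,2-dioxaborolane) | C=CB1OC(C)(C)C(C)(C)O1 | starting material
5 | isopropenylmagnesium bromide | CC(=C)[Mg]Br | starting material
6 | bromomagnesium isopropenyl(vinyl)(pinacolato)borate (not isolated) | C=C[B-]1(C(C)=C)OC(C)(C)C(C)(C)O1.[Mg+]Br | intermediate
7 | 4,4,5,5-tetramethyl-2-[(2R)-3-methyl-1-[2,4,6-tris(methoxymethoxy)phenyl]but-3-en-2-yl]-1,3,2-dioxaborolane (not isolated) | C=C(C)[C@H](B1OC(C)(C)C(C)(C)O1)Cc1c(OCOC)cc(OCOC)cc1OCOC | intermediate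
8 | (2R)-3-methyl-1-[2,4,6-tris(methoxymethoxy)phenyl]but-3-en-2-ol | C=C(C)[C@H](O)Cc1c(OCOC)cc(OCOC)cc1OCOC | intermediate
9 | {[(3R)-3-hydroxy-5,7-bis(methoxymethoxy)-2-methyl-3,4-dihydro-2H-chromen-2-yl]methyl}mercury trifluoroacetate, both C2 epimers (not isolated) | FC(F)(F)C(=O)O[Hg]CC1(C)Oc2cc(OCOC)cc(OCOC)c2C[C@H]1O | intermediate
10 | (3R)-5,7-bis(methoxymethoxy)-2,2-dimethyl-3,4-dihydro-2H-chromen-3-ol | CC1(C)Oc2cc(OCOC)cc(OCOC)c2C[C@H]1O | intermediate
11 | 1-bromo-4-(methoxymethoxy)benzene | COCOc1ccc(Br)cc1 | starting material
12 | N-methoxy-N-methylacrylamide | CON(C)C(=O)C=C | starting material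
13 | (2E)-N-methoxy-3-[4-(methoxymethoxy)phenyl]-N-methylprop-2-enamide | CON(C)C(=O)/C=C/c1ccc(OCOC)cc1 | intermediate
14 | C6-lithiated lithium alkoxide of 10 (not isolated) | CC1(C)Oc2cc(OCOC)c([Li])c(OCOC)c2C[C@H]1O[Li] | intermediate
15 | tetrahedral lithium adduct of 14 and 13 (not isolated) | CC1(C)Oc2cc(OCOC)c(C(O[Li])(N(C)OC)/C=C/c3ccc(OCOC)cc3)c(OCOC)c2C[C@H]1O[Li] | intermediate
16 | (2E)-1-[(3R)-3-hydroxy-5,7-bis(methoxymethoxy)-2,2-dimethyl-3,4-dihydro-2H-chromen-6-yl]-3-[4-(methoxymethoxy)phenyl]prop-2-en-1-one | CC1(C)Oc2cc(OCOC)c(C(=O)/C=C/c3ccc(OCOC)cc3)c(OCOC)c2C[C@H]1O | intermediate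
17 | (2E)-3-(4-hydroxyphenyl)-1-[(3R)-3,5,7-trihydroxy-2,2-dimethyl-3,4-dihydro-2H-chromen-6-yl]prop-2-en-1-one | CC1(C)Oc2cc(O)c(C(=O)/C=C/c3ccc(O)cc3)c(O)c2C[C@H]1O | target

**Step count and risks**

Total step count: 7. Longest linear sequence: 6 steps (1, 2, 3, 4, 6, 7); step 5 is a one-step side branch.

Steps most likely to fail:

1. Step 4 (proposed new method). The electron-rich ring may be mercurated faster than the alkene is activated. The borohydride work-up returns any aryl–Hg bond to C–H, which is why more than two equivalents are used, but conversion may stall. The weakly nucleophilic aryl ether oxygen may also fail to capture the mercurinium ion, or further MOM groups may be lost. The fallback uses known chemistry only and sets out from 8. All three MOM groups are removed (HCl cat., MeOH, rt) to give 2-[(2R)-2-hydroxy-3-methylbut-3-en-1-yl]benzene-1,3,5-triol F1. A free ortho phenol (the two are equivalent) is then cyclised by classical oxymercuration–demercuration (Hg(OAc)2, THF, rt; then NaBH4, NaOH) through {[(3R)-3,5,7-trihydroxy-2-methyl-3,4-dihydro-2H-chromen-2-yl]methyl}mercury acetate F2 to (3R)-2,2-dimethyl-3,4-dihydro-2H-chromene-3,5,7-triol F3. The two phenols are re-protected selectively (MOMCl 2.1 equiv, i-Pr2NEt, CH2Cl2, 0 °C), which returns to the route at 10.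

2. Step 3 (key step). Oxidative addition and alkene binding may be slow at the di-ortho-alkoxy, electron-rich aryl bromide, and bromide may inhibit the cationic pathway. Direct Suzuki-type alkenyl transfer or protodeboronation would then compete and the enantioselectivity could erode. The fallback keeps the two-bond event but changes the electrophile class to a triflate, so that no halide is released from the arene. It sets out from 2. Directed lithiation (n-BuLi, THF, 0 °C) gives 2,4,6-tris(methoxymethoxy)phenyllithium F4, which is trapped with B(OMe)3 as lithium trimethoxy[2,4,6-tris(methoxymethoxy)phenyl]borate F5. Oxidation (H2O2, NaOH) gives 2,4,6-tris(methoxymethoxy)phenol F6, and Tf2O/pyridine gives 2,4,6-tris(methoxymethoxy)phenyl trifluoromethanesulfonate F7. This triflate replaces 3 in the coupling with borate 6 under the same catalyst, giving 7 and, after the oxidative work-up, returning to the route at 8.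

3. Step 6. The hindered dianion may add in a conjugate sense to the enamide or transfer the acyl group incompletely, and some metalation at C8 would lower the material balance. The fallback builds the enone by condensation instead of acyl substitution and sets out from 14 (made from 10 as in step 6). Quenching with N-methoxy-N-methylacetamide gives, through the tetrahedral lithium adduct F8, the methyl ketone 1-[(3R)-3-hydroxy-5,7-bis(methoxymethoxy)-2,2-dimethyl-3,4-dihydro-2H-chromen-6-yl]ethan-1-one F9. Claisen–Schmidt condensation of this ketone with commercial 4-(methoxymethoxy)benzaldehyde (KOH, EtOH, rt) returns to the route at 16.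

**Further compounds**

F1 | step 4 | 2-[(2R)-2-hydroxy-3-methylbut-3-en-1-yl]benzene-1,3,5-triol | C=C(C)[C@H](O)Cc1c(O)cc(O)cc1O
F2 | step 4 | {[(3R)-3,5,7-trihydroxy-2-methyl-3,4-dihydro-2H-chromen-2-yl]methyl}mercury acetate, both C2 epimers | CC(=O)O[Hg]CC1(C)Oc2cc(O)cc(O)c2C[C@H]1O
F3 | step 4 | (3R)-2,2-dimethyl-3,4-dihydro-2H-chromene-3,5,7-triol | CC1(C)Oc2cc(O)cc(O)c2C[C@H]1O
F4 | step 3 | 2,4,6-tris(methoxymethoxy)phenyllithium | [Li]c1c(OCOC)cc(OCOC)cc1OCOC
F5 | step 3 | lithium trimethoxy[2,4,6-tris(methoxymethoxy)phenyl]borate | [Li+].CO[B-](OC)(OC)c1c(OCOC)cc(OCOC)cc1OCOC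
F6 | step 3 | 2,4,6-tris(methoxymethoxy)phenol | Oc1c(OCOC)cc(OCOC)cc1OCOC
F7 | step 3 | 2,4,6-tris(methoxymethoxy)phenyl trifluoromethanesulfonate | O=S(=O)(Oc1c(OCOC)cc(OCOC)cc1OCOC)C(F)(F)F
F8 | step 6 | tetrahedral lithium adduct of 14 and N-methoxy-N-methylacetamide | CC1(C)Oc2cc(OCOC)c(C(C)(O[Li])N(C)OC)c(OCOC)c2C[C@H]1O[Li]
F9 | step 6 | 1-[(3R)-3-hydroxy-5,7-bis(methoxymethoxy)-2,2-dimethyl-3,4-dihydro-2H-chromen-6-yl]ethan-1-one | CC1(C)Oc2cc(OCOC)c(C(C)=O)c(OCOC)c2C[C@H]1O
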